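**Plan**
1. Cuts: the ester C–O bond to the hydroxymethylglutarate, the C3–C4 bond of the dienoic acid, and the ring bonds C4'–C5' and C1'–C6' (ring: C1' carbinol, C2' methyl-bearing sp2 carbon, C3', C4' carbonyl, C5' CH2, C6' quaternary carbon; chain C1–C5 counted from the acid).
2. Enabling feature: C1'(OH)–C2'(CH3)=C3'–C4'(=O) with a carbon on C1' is a masked 3-hydroxy-4-methyl-2-pyrone (pyrone 3-OH = C1'–OH, ring O = C4' oxygen, lactone C=O = chain C5); C5'–C6'(CH3)(CHO) is methacrolein.
3. Forward: the pyrone is made in 3 steps, then an amine-catalysed formal [4+2] closes the carbocycle as a 2-oxabicyclo[2.2.2]octenone; its lactone bridge C1'–C(=O)–O–C4' is not in the target and is dismantled afterwards.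
4. Bridge relay: reduction of the aldehyde lets the exo CH2OH open the bridge to a cis-fused γ-lactone; lactol, alkyne, E-vinylstannane and a copper-mediated coupling with a Z-iodoenoate then build the chain.
5. The glutarate arrives as a mono-allyl ester from (S)-mevalonolactone; esterification, desilylation, allylic oxidation and deallylation finish the route.
6. Stereochemistry: C1'/C6' from the catalyst-controlled exo cycloaddition (relative configuration certified by the lactone relay), the glutarate carbinol from the chiral pool, 4E from syn-hydrostannylation, 2Z from anti-hydroiodination.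

Key step: step 4

Remark: the target as drawn has the acyloxymethyl group on C6' trans to the C1' hydroxyl and cis to the dienoic acid chain, (1'R,6'S), with a (3R) glutarate; (S)-mevalonolactone is taken to be purchasable like its antipode.

Step 1
Reactants: 1 methyl methoxyacetate; 2 4,4-dimethoxybutan-2-one
Product: 3 methyl 3-hydroxy-2,5,5-trimethoxy-3-methylpentanoate (diastereomer mixture)
Conditions: LiN(iPr)2, THF, −78 °C; then 2, −78 °C; AcOH quench
Reagents that add atoms: none
Why: Directed crossed aldol addition, in which the preformed lithium ester enolate should add to the methyl ketone at −78 °C faster than it enolises it; both new stereocentres are erased in step 2, so the mixture is used as such.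

Step 2
Reactants: 3 methyl 3-hydroxy-2,5,5-trimethoxy-3-methylpentanoate
Product: 5 3-methoxy-4-methyl-2H-pyran-2-one, via unsaturated ester 4 (not isolated)
Conditions: TsOH·H2O (cat.), toluene, reflux, MeOH distilled off
Reagents that add atoms: none
Why: Acid-mediated E1 dehydration of the tertiary β-hydroxy ester to the 2-methoxy enoate 4, unmasking of the acetal and enol-lactonisation with loss of methanol should give the 2-pyrone (acetal-based pyrone synthesis); the methyl enol ether keeps C2 from ketonising and so blocks the competing Paal–Knorr closure to a furan.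

Step 3
Reactants: 5 3-methoxy-4-methyl-2H-pyran-2-one
Product: 6 3-hydroxy-4-methyl-2H-pyran-2-one
Conditions: BBr3, CH2Cl2, −78 to 0 °C; aqueous work-up
Reagents that add atoms: none
Why: O-Demethylation with BBr3, which should cleave the methyl enol ether as it does an aryl methyl ether and leave the pyrone nucleus intact.

Step 4
Reactants: 6 3-hydroxy-4-methyl-2H-pyran-2-one; 7 methacrolein (2-methylprop-2-enal)
Product: 8 (1S,4R,8R)-4-hydroxy-5,8-dimethyl-3-oxo-2-oxabicyclo[2.2.2]oct-5-ene-8-carbaldehyde
Conditions: 9-amino-9-deoxy-epi-quinidine or 9-amino-9-deoxy-epi-quinine (10 mol%, the pseudo-enantiomer that leads to the 1S,4R,8R adduct), CF3CO2H (20 mol%), CH2Cl2, −20 °C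
Reagents that add atoms: none
Why: The quinuclidine of the bifunctional primary amine deprotonates the 3-hydroxyl of 6 to a dienolate whose nucleophilic terminus is pyrone C6 (the future C4'), the primary amine turns 7 into an iminium ion, vinylogous Michael addition to the unsubstituted β-carbon makes the C4'–C5' bond, and the resulting enamine carbon then attacks the now strongly electrophilic α-keto lactone carbonyl to make the C1'–C6' bond before hydrolysis releases the catalyst. The closest known reaction type is the cinchona amine-catalysed Diels–Alder reaction of 3-hydroxy-2-pyrones with α,β-unsaturated carbonyl compounds. The carbocycle is closed as a formal [4+2] cycloaddition whose second bond forms by a 6-(enolexo)-exo-trig aldol closure, the pyranone ring surviving as the lactone bridge of a 2-oxabicyclo[2.2.2]octene. C4' (bicycle C1) is set by catalyst-controlled facial attack in the Michael step, C1' (bicycle C4) is then fixed by the bicyclic constraint, and C6' (bicycle C8) by the exo placement of the formyl-bearing enamine, which is expected because α-substituted acroleins characteristically add to cyclic dienes with the formyl group exo and because the catalyst backbone, ion-paired to the lactone and alkoxide oxygens, should hold the enamine nitrogen on the lactone side. Regioselectivity follows from polarity alone (dienolate terminus to the β-carbon, enamine carbon to the ketone), so the selectivities that must be won are exo over endo and one enantiomer. The hindered bond between the two fully substituted carbons becomes accessible because it forms intramolecularly on an activated ketone.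

Step 5
Reactants: 8 (1S,4R,8R)-4-hydroxy-5,8-dimethyl-3-oxo-2-oxabicyclo[2.2.2]oct-5-ene-8-carbaldehyde
Product: 10 (3aS,5S,7aR)-5,7a-dihydroxy-3a,7-dimethyl-3a,4,5,7a-tetrahydro-2-benzofuran-1(3H)-one, via hydroxymethyl bridged lactone 9 (not isolated)
Conditions: NaBH4, MeOH, −40 to 0 °C; then K2CO3 (cat.), rt
Reagents that add atoms: none
Why: Chemoselective hydride reduction of the aldehyde followed by intramolecular transesterification, in which the exo CH2OH, eclipsed with the C1'–CO bond, should open the strained bridged δ-lactone to the cis-fused γ-lactone and release the C4' hydroxyl; only the exo adduct can do this, so the relay certifies the C1'/C6' relationship without changing any stereocentre.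

Step 6
Reactants: 10 (3aS,5S,7aR)-5,7a-dihydroxy-3a,7-dimethyl-3a,4,5,7a-tetrahydro-2-benzofuran-1(3H)-one
Product: 11 (3aS,5S,7aR)-5-[(tert-butyldimethylsilyl)oxy]-7a-hydroxy-3a,7-dimethyl-3a,4,5,7a-tetrahydro-2-benzofuran-1(3H)-one
Conditions: TBSCl, imidazole, DMF, 0 °C to rt
Reagents that add atoms: tert-butyldimethylsilyl chloride, CC(C)(C)[Si](C)(C)Cl
Why: Standard silylation, selective for the secondary allylic alcohol over the hindered tertiary one; it keeps C4' at the alcohol level so that no enone is present while the primary hydroxyl is later free.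

Step 7
Reactants: 11 (3aS,5S,7aR)-5-[(tert-butyldimethylsilyl)oxy]-7a-hydroxy-3a,7-dimethyl-3a,4,5,7a-tetrahydro-2-benzofuran-1(3H)-one
Product: 12 (3aS,5S,7aR)-5-[(tert-butyldimethylsilyl)oxy]-3a,7-dimethyl-1,3,3a,4,5,7a-hexahydro-2-benzofuran-1,7a-diol (lactol, both C1 epimers)
Conditions: iBu2AlH (2.5 equiv), CH2Cl2, −78 °C; aqueous potassium sodium tartrate
Reagents that add atoms: none
Why: Low-temperature DIBAL-H reduction of a γ-lactone should stop at the aluminium hemiacetal and give the lactol on work-up, the first equivalent being consumed by the tertiary hydroxyl.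

Step 8
Reactants: 12 (3aS,5S,7aR)-5-[(tert-butyldimethylsilyl)oxy]-3a,7-dimethyl-1,3,3a,4,5,7a-hexahydro-2-benzofuran-1,7a-diol
Product: 13 (1R,4S,6S)-4-[(tert-butyldimethylsilyl)oxy]-1-ethynyl-6-(hydroxymethyl)-2,6-dimethylcyclohex-2-en-1-ol
Conditions: dimethyl (1-diazo-2-oxopropyl)phosphonate, K2CO3, MeOH, 0 °C to rt
Reagents that add atoms: dimethyl (1-diazo-2-oxopropyl)phosphonate, COP(=O)(OC)C(=[N+]=[N-])C(C)=O
Why: Seyferth–Gilbert homologation with the Ohira–Bestmann reagent acts on the hydroxy aldehyde form of the lactol and should convert chain C5 into the terminal alkyne by 1,2-hydrogen shift of the alkylidene carbene, freeing the primary hydroxyl without touching the silyl ether or the stereocentres.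

Step 9
Reactants: 13 (1R,4S,6S)-4-[(tert-butyldimethylsilyl)oxy]-1-ethynyl-6-(hydroxymethyl)-2,6-dimethylcyclohex-2-en-1-ol
Product: 14 (1R,4S,6S)-4-[(tert-butyldimethylsilyl)oxy]-6-(hydroxymethyl)-2,6-dimethyl-1-[(E)-2-(tributylstannyl)ethenyl]cyclohex-2-en-1-ol
Conditions: Bu3SnH, Pd(PPh3)2Cl2 (3 mol%), THF, 0 °C
Reagents that add atoms: tributyltin hydride, CCCC[SnH](CCCC)CCCC
Why: Palladium-catalysed syn-hydrostannylation should place tin on the terminal carbon, away from the fully substituted propargylic carbinol, and so set the 4E alkene; it is run before any allyl ester is present because palladium with Bu3SnH would cleave one.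

Step 10
Reactants: 15 but-2-ynoic acid
Product: 16 (Z)-3-iodobut-2-enoic acid
Conditions: NaI, AcOH, 115 °C
Reagents that add atoms: sodium iodide, [Na+].[I-]
Why: Anti hydroiodination of the ynoic acid (conjugate addition of iodide, then protonation) should give the Z-β-iodo acid, which fixes the 2Z geometry.

Step 11
Reactants: 16 (Z)-3-iodobut-2-enoic acid
Product: 17 allyl (Z)-3-iodobut-2-enoate
Conditions: allyl bromide, K2CO3, DMF, rt
Reagents that add atoms: allyl bromide, C=CCBr
Why: SN2 O-alkylation of the carboxylate under mild base, which leaves the vinyl iodide geometry untouched.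

Step 12
Reactants: 14 (1R,4S,6S)-4-[(tert-butyldimethylsilyl)oxy]-6-(hydroxymethyl)-2,6-dimethyl-1-[(E)-2-(tributylstannyl)ethenyl]cyclohex-2-en-1-ol; 17 allyl (Z)-3-iodobut-2-enoate
Product: 18 allyl (2Z,4E)-5-[(1R,4S,6S)-4-[(tert-butyldimethylsilyl)oxy]-1-hydroxy-6-(hydroxymethyl)-2,6-dimethylcyclohex-2-en-1-yl]-3-methylpenta-2,4-dienoate
Conditions: Cu(O2CC4H3S) (copper thiophene-2-carboxylate, 1.5 equiv), NMP, 0 °C to rt
Reagents that add atoms: none
Why: Copper-mediated Stille-type (Liebeskind) coupling, in which tin-to-copper transmetalation and coupling with the β-iodoenoate should proceed with retention at both alkenes to give the (2Z,4E)-dienoate without palladium, so the allyl ester and free hydroxyls are tolerated.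

Step 13
Reactants: 19 (S)-mevalonolactone [(4S)-4-hydroxy-4-methyloxan-2-one]
Product: 21 allyl (3S)-3,5-dihydroxy-3-methylpentanoate, via potassium mevalonate 20 (not isolated)
Conditions: KOH (1.0 equiv), MeOH/H2O, rt; evaporate; allyl bromide, DMF, rt
Reagents that add atoms: potassium hydroxide, [K+].[OH-]; allyl bromide, C=CCBr
Why: Saponification of the lactone and SN2 alkylation of the carboxylate should give the open-chain allyl ester without involving the stereocentre; the product is used promptly to avoid relactonisation.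

Step 14
Reactants: 21 allyl (3S)-3,5-dihydroxy-3-methylpentanoate
Product: 22 (3S)-5-(allyloxy)-3-hydroxy-3-methyl-5-oxopentanoic acid
Conditions: TEMPO (cat.), PhI(OAc)2, MeCN/H2O, rt
Reagents that add atoms: water, O
Why: TEMPO/PhI(OAc)2 oxidation should take the primary alcohol to the acid through the aldehyde hydrate while the tertiary alcohol and allyl ester are inert, so the two glutarate arms are differentiated with the chiral-pool configuration retained.

Step 15
Reactants: 18 allyl (2Z,4E)-5-[(1R,4S,6S)-4-[(tert-butyldimethylsilyl)oxy]-1-hydroxy-6-(hydroxymethyl)-2,6-dimethylcyclohex-2-en-1-yl]-3-methylpenta-2,4-dienoate; 22 (3S)-5-(allyloxy)-3-hydroxy-3-methyl-5-oxopentanoic acid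
Product: 23 allyl (2Z,4E)-5-[(1R,4S,6S)-6-({[(3R)-5-(allyloxy)-3-hydroxy-3-methyl-5-oxopentanoyl]oxy}methyl)-4-[(tert-butyldimethylsilyl)oxy]-1-hydroxy-2,6-dimethylcyclohex-2-en-1-yl]-3-methylpenta-2,4-dienoate
Conditions: EDC·HCl, DMAP, CH2Cl2, 0 °C to rt
Reagents that add atoms: none
Why: Steglich esterification should acylate only the primary neopentyl hydroxyl, since the two tertiary hydroxyls (ring carbinol and glutarate) do not react under carbodiimide/DMAP conditions; the glutarate descriptor changes from S to R only because the ranking of its two arms changes.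

Step 16
Reactants: 23 the silyl ether from step 15
Product: 24 allyl (2Z,4E)-5-[(1R,4S,6S)-6-({[(3R)-5-(allyloxy)-3-hydroxy-3-methyl-5-oxopentanoyl]oxy}methyl)-1,4-dihydroxy-2,6-dimethylcyclohex-2-en-1-yl]-3-methylpenta-2,4-dienoate
Conditions: HF·pyridine, pyridine, THF, 0 °C to rt
Reagents that add atoms: none
Why: Fluoride-mediated Si–O cleavage of the secondary TBS ether under buffered, weakly acidic conditions that should spare the esters, the tertiary allylic alcohol and the Z-enoate.

Step 17
Reactants: 24 the allylic alcohol from step 16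
Product: 25 allyl (2Z,4E)-5-[(1R,6S)-6-({[(3R)-5-(allyloxy)-3-hydroxy-3-methyl-5-oxopentanoyl]oxy}methyl)-1-hydroxy-2,6-dimethyl-4-oxocyclohex-2-en-1-yl]-3-methylpenta-2,4-dienoate
Conditions: MnO2 (activated, excess), CH2Cl2, rt
Reagents that add atoms: none
Why: MnO2 oxidation is selective for the allylic secondary alcohol and unveils the enone only after the primary oxygen has been acylated, so intramolecular oxa-Michael addition to C2' cannot occur.

Step 18
Reactants: 25 the bis-allyl ester from step 17
Product: 26 (2Z,4E)-5-[(1R,6S)-6-({[(3R)-4-carboxy-3-hydroxy-3-methylbutanoyl]oxy}methyl)-1-hydroxy-2,6-dimethyl-4-oxocyclohex-2-en-1-yl]-3-methylpenta-2,4-dienoic acid (target)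
Conditions: Pd(PPh3)4 (5 mol%), morpholine, THF, rt; work-up at pH 3
Reagents that add atoms: none
Why: Tsuji–Trost deallylation, in which zerovalent palladium ionises both allyl esters and morpholine traps the allyl groups, should release the two acids under near-neutral conditions that do not endanger the tertiary allylic alcohol, the β-hydroxy ester or the 2Z alkene.

**Compound list**
1 | methyl methoxyacetate | COCC(=O)OC | starting material
2 | 4,4-dimethoxybutan-2-one | CC(=O)CC(OC)OC | starting material
3 | methyl 3-hydroxy-2,5,5-trimethoxy-3-methylpentanoate (diastereomer mixture) | COC(C(=O)OC)C(C)(O)CC(OC)OC | intermediate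
4 | methyl 2,5,5-trimethoxy-3-methylpent-2-enoate (E/Z) | COC(C(=O)OC)=C(C)CC(OC)OC | intermediate (not isolated)
5 | 3-methoxy-4-methyl-2H-pyran-2-one | COC1=C(C)C=COC1=O | intermediate
6 | 3-hydroxy-4-methyl-2H-pyran-2-one | CC1=C(O)C(=O)OC=C1 | intermediate
7 | methacrolein | CC(=C)C=O | starting material
8 | (1S,4R,8R)-4-hydroxy-5,8-dimethyl-3-oxo-2-oxabicyclo[2.2.2]oct-5-ene-8-carbaldehyde | CC1=C[C@@H]2C[C@@](C)(C=O)[C@@]1(O)C(=O)O2 | intermediate
9 | (1S,4R,8S)-4-hydroxy-8-(hydroxymethyl)-5,8-dimethyl-2-oxabicyclo[2.2.2]oct-5-en-3-one | CC1=C[C@@H]2C[C@@](C)(CO)[C@@]1(O)C(=O)O2 | intermediate (not isolated)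
10 | (3aS,5S,7aR)-5,7a-dihydroxy-3a,7-dimethyl-3a,4,5,7a-tetrahydro-2-benzofuran-1(3H)-one | CC1=C[C@@H](O)C[C@@]2(C)COC(=O)[C@@]12O | intermediate
11 | (3aS,5S,7aR)-5-[(tert-butyldimethylsilyl)oxy]-7a-hydroxy-3a,7-dimethyl-3a,4,5,7a-tetrahydro-2-benzofuran-1(3H)-one | CC1=C[C@@H](O[Si](C)(C)C(C)(C)C)C[C@@]2(C)COC(=O)[C@@]12O | intermediate
12 | (3aS,5S,7aR)-5-[(tert-butyldimethylsilyl)oxy]-3a,7-dimethyl-1,3,3a,4,5,7a-hexahydro-2-benzofuran-1,7a-diol (both C1 epimers) | CC1=C[C@@H](O[Si](C)(C)C(C)(C)C)C[C@@]2(C)COC(O)[C@@]12O | intermediate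
13 | (1R,4S,6S)-4-[(tert-butyldimethylsilyl)oxy]-1-ethynyl-6-(hydroxymethyl)-2,6-dimethylcyclohex-2-en-1-ol | CC1=C[C@@H](O[Si](C)(C)C(C)(C)C)C[C@@](C)(CO)[C@@]1(O)C#C | intermediate
14 | (1R,4S,6S)-4-[(tert-butyldimethylsilyl)oxy]-6-(hydroxymethyl)-2,6-dimethyl-1-[(E)-2-(tributylstannyl)ethenyl]cyclohex-2-en-1-ol | CC1=C[C@@H](O[Si](C)(C)C(C)(C)C)C[C@@](C)(CO)[C@@]1(O)/C=C/[Sn](CCCC)(CCCC)CCCC | intermediate
15 | but-2-ynoic acid | CC#CC(=O)O | starting material
16 | (Z)-3-iodobut-2-enoic acid | C/C(I)=C/C(=O)O | intermediate
17 | allyl (Z)-3-iodobut-2-enoate | C/C(I)=C/C(=O)OCC=C | intermediate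
18 | allyl (2Z,4E)-5-[(1R,4S,6S)-4-[(tert-butyldimethylsilyl)oxy]-1-hydroxy-6-(hydroxymethyl)-2,6-dimethylcyclohex-2-en-1-yl]-3-methylpenta-2,4-dienoate | CC1=C[C@@H](O[Si](C)(C)C(C)(C)C)C[C@@](C)(CO)[C@@]1(O)/C=C/C(C)=C\C(=O)OCC=C | intermediate
19 | (S)-mevalonolactone, (4S)-4-hydroxy-4-methyloxan-2-one | O=C1OCC[C@](C)(O)C1 | starting material
20 | potassium (3S)-3,5-dihydroxy-3-methylpentanoate | [K+].[O-]C(=O)C[C@@](C)(O)CCO | intermediate (not isolated)
21 | allyl (3S)-3,5-dihydroxy-3-methylpentanoate | OCC[C@](C)(O)CC(=O)OCC=C | intermediate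
22 | (3S)-5-(allyloxy)-3-hydroxy-3-methyl-5-oxopentanoic acid | OC(=O)C[C@](C)(O)CC(=O)OCC=C | intermediate
23 | allyl (2Z,4E)-5-[(1R,4S,6S)-6-({[(3R)-5-(allyloxy)-3-hydroxy-3-methyl-5-oxopentanoyl]oxy}methyl)-4-[(tert-butyldimethylsilyl)oxy]-1-hydroxy-2,6-dimethylcyclohex-2-en-1-yl]-3-methylpenta-2,4-dienoate | CC1=C[C@@H](O[Si](C)(C)C(C)(C)C)C[C@@](C)(COC(=O)C[C@](C)(O)CC(=O)OCC=C)[C@@]1(O)/C=C/C(C)=C\C(=O)OCC=C | intermediate
24 | allyl (2Z,4E)-5-[(1R,4S,6S)-6-({[(3R)-5-(allyloxy)-3-hydroxy-3-methyl-5-oxopentanoyl]oxy}methyl)-1,4-dihydroxy-2,6-dimethylcyclohex-2-en-1-yl]-3-methylpenta-2,4-dienoate | CC1=C[C@@H](O)C[C@@](C)(COC(=O)C[C@](C)(O)CC(=O)OCC=C)[C@@]1(O)/C=C/C(C)=C\C(=O)OCC=C | intermediate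
25 | allyl (2Z,4E)-5-[(1R,6S)-6-({[(3R)-5-(allyloxy)-3-hydroxy-3-methyl-5-oxopentanoyl]oxy}methyl)-1-hydroxy-2,6-dimethyl-4-oxocyclohex-2-en-1-yl]-3-methylpenta-2,4-dienoate | CC1=CC(=O)C[C@@](C)(COC(=O)C[C@](C)(O)CC(=O)OCC=C)[C@@]1(O)/C=C/C(C)=C\C(=O)OCC=C | intermediate
26 | (2Z,4E)-5-[(1R,6S)-6-({[(3R)-4-carboxy-3-hydroxy-3-methylbutanoyl]oxy}methyl)-1-hydroxy-2,6-dimethyl-4-oxocyclohex-2-en-1-yl]-3-methylpenta-2,4-dienoic acid | CC1=CC(=O)C[C@@](C)(COC(=O)C[C@](C)(O)CC(=O)O)[C@@]1(O)/C=C/C(C)=C\C(=O)O | target

**Count**
Total steps: 18. Longest linear sequence: 14 (steps 1–9, 12, 15–18).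

**Steps most likely to fail**

Step 4. The enamine aldol closure may place the formyl group on the alkene side (endo) instead of the lactone side, and facial control may be low or eroded by retro-aldol opening of the adduct; the sense of induction is to be established on the first run. Fallback, from 6 and 7, back at 10: catalyst control is given up. Compounds 6 and 7 are combined under Et3N in CH2Cl2, the plain base-catalysed mode, which should give the racemic exo adduct F1 together with its endo isomer. NaBH4 and then K2CO3 in MeOH should convert only F1 into the racemic γ-lactone diol F2, because the endo-derived alcohol cannot lactonise and is removed by chromatography; the relative configuration is thus sorted by constitution. Lipase-mediated acetylation of the secondary allylic alcohol (Pseudomonas cepacia lipase, vinyl acetate) is expected, from the usual size rule for lipases, to acylate the (5S) antipode and give the acetate F3, which is separated from the unreacted antipode. Methanolysis of F3 (K2CO3, MeOH) returns 10.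

Step 2. Under acid the tertiary β-hydroxy ester may undergo retro-aldol cleavage, or close through its hydroxyl onto the unmasked aldehyde, faster than it dehydrates. Fallback, from 2, back at 5: the C2=C3 double bond is made by olefination instead of dehydration. Horner–Wadsworth–Emmons reaction of 2 with methyl 2-(dimethoxyphosphoryl)-2-methoxyacetate (NaH, THF) should give the unsaturated ester 4 as an isolated E/Z mixture. LiOH in THF/H2O then gives 2,5,5-trimethoxy-3-methylpent-2-enoic acid F4. Heating F4 in AcOH with a catalytic amount of H2SO4 should equilibrate the enol ether geometry and close the acid onto the unmasked aldehyde, giving 5 with loss of methanol.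

Step 8. The hindered, α-hydroxylated aldehyde is present only in small amount beside the lactol, so homologation may be sluggish and base-induced α-ketol rearrangement may intervene. Fallback, from 12, back at 18: the alkyne and tin are avoided. Wittig methylenation of the lactol (Ph3P=CH2, THF, 0 °C to rt) should give the vinyl carbinol F5. A ligand-free Mizoroki–Heck reaction of F5 with 17 (Pd(OAc)2, Ag2CO3, DMF) should then couple at the terminal carbon of the tertiary allylic alcohol; β-hydride elimination gives the 4E alkene with the 2Z geometry of 17 retained, which is 18.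

**Further compounds**
F1 | step 4 | rac-(1S,4R,8R)-4-hydroxy-5,8-dimethyl-3-oxo-2-oxabicyclo[2.2.2]oct-5-ene-8-carbaldehyde (racemate, relative configuration shown) | CC1=C[C@@H]2C[C@@](C)(C=O)[C@@]1(O)C(=O)O2
F2 | step 4 | rac-(3aS,5S,7aR)-5,7a-dihydroxy-3a,7-dimethyl-3a,4,5,7a-tetrahydro-2-benzofuran-1(3H)-one (racemate, relative configuration shown) | CC1=C[C@@H](O)C[C@@]2(C)COC(=O)[C@@]12O
F3 | step 4 | (3aS,5S,7aR)-7a-hydroxy-3a,7-dimethyl-1-oxo-1,3,3a,4,5,7a-hexahydro-2-benzofuran-5-yl acetate | CC1=C[C@@H](OC(C)=O)C[C@@]2(C)COC(=O)[C@@]12O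
F4 | step 2 | 2,5,5-trimethoxy-3-methylpent-2-enoic acid (E/Z) | COC(C(=O)O)=C(C)CC(OC)OC
F5 | step 8 | (1R,4S,6S)-4-[(tert-butyldimethylsilyl)oxy]-1-ethenyl-6-(hydroxymethyl)-2,6-dimethylcyclohex-2-en-1-ol | CC1=C[C@@H](O[Si](C)(C)C(C)(C)C)C[C@@](C)(CO)[C@@]1(O)C=C
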